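If target were to lead side product at 3.0 d in the 0.20 M flask, c(target) would have to stand above c(side product), which the west and north-east runs read on average at 35.0% at that time.

| setting | west | north-east | flask |
|---|---|---|---|
| substrate | 0.13 M | 0.30 M | 0.20 M |
| remark | run made earlier | run made earlier |  |
| time |  |  | 3.0 d |

| run | time / d | side product / % | target / % |
|---|---|---|---|
| west | 0.500 | 29 | 22 |
| west | 1.04 | 36 | 5 |
| west | 1.67 | 37 | 1 |
| west | 2.08 | 39 | 0 |
| west | 2.50 | 36 | 0 |
| west | 3.00 | 36 | 1 |
| north-east | 0.500 | 29 | 22 |
| north-east | 1.04 | 37 | 6 |
| north-east | 1.67 | 37 | 0 |
| north-east | 2.08 | 37 | 0 |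
| north-east | 2.50 | 36 | 3 |
| north-east | 3.00 | 34 | 0 |

(each reading ± 1.5 percentage points)

* share of side product in side product plus target at 40 min
* share of side product in side product plus target at 3.0 d
* which of side product and target there is more of at 3.0 d

- the numbers in the tables scatter with a standard deviation of 1.5 percentage points

Turned round, the question becomes how far c(target) stands from that level. At 0.500 d both runs read target at 22%, below side product at 29%, and c(target) then falls. At 3.00 d the west run reads target as the small term, so the reckoning here computes that correction, with the share of side product close to one minus c(target)/c(side product). Call k the fall constant of target: the natural logarithm of the factor by which target drops between the first two readings, divided by the time between them, with the two second readings averaged. This gives 2.57 d⁻¹, read as a first-order decay, and the reckoning carries it to the 0.20 M flask because the runs at 0.13 M and 0.30 M read target alike at 0.500 d. Carried to 3.0 d, it leaves 0.0359% of target, a factor 975 under the level needed. So side product leads, with a share of 99.9%. For the opposite outcome, reckoned from the reading at 0.500 d, k would have to be −0.186 d⁻¹, a growing target. The early time 40 min lies before the first reading; the share read nearest, at 0.500 d, is 56.9%.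

The forecast gives 3% at 40 min, >99.9% at 3.0 d and side product in the lead, and says of its early figure “so this is extrapolated”.

The 0.20 M flask gives 99.9% at 3.0 d, with side product ahead at 36.9% against 0.0428%, and 36.7% at 40 min. With the reverse step from intermediate C to intermediate B struck out, its 40 min share comes to 91.6%. Applied to this flask's 2.17% of target at 1.50 d, k gives 0.0459% at 3.0 d; the flask holds 0.0428%.

    substrate → intermediate A (k = 4.80 × 10⁻⁴ s⁻¹)
    intermediate A → intermediate B (k = 0.00960 s⁻¹)
    intermediate B ⇌ intermediate C (K = 0.110, k = 0.00220 s⁻¹)
    intermediate C → side product (k = 2.10 × 10⁻⁴ s⁻¹)
    intermediate B → target (k = 3.90 × 10⁻⁵ s⁻¹)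
    intermediate C ⇌ intermediate D (K = 2.60, k = 1.30 × 10⁻⁴ s⁻¹)
    target → over-reaction product (k = 3.80 × 10⁻⁵ s⁻¹)
    substrate ⇌ dormant form (K = 0.630, k = 0.00300 s⁻¹)

For the same flask with 0.080 M of substrate, k, read as first order, carries no concentration, so the estimate again gives 0.0359% of target and a share of 99.9%. The computed flask gives 99.9%.

Readings and results were computed for substances that don't exist; noise was put on by code.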